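Atom labels C1–C15 follow germacrane numbering: C1 ketone, C2=C3 furanone alkene, C4=C5 Z-alkene, C6 lactone carbinol, C7, C8 angelate carbinol, C9 CH2, C10 quaternary. The target is 6R,7R,8S,10R. Descriptors change in some intermediates only because CIP priorities change. Catalysts, ligands and solvents are not numbered.

## Retrosynthetic overview
1. The furanone forms last, by hydrative cycloisomerisation of the ten-membered γ-hydroxy-ynone 19.
2. Key step: 19 comes from intramolecular carbonylative Sonogashira closure of acyclic (Z)-vinyl iodide / tertiary propargylic alcohol 17. C3 is carbon monoxide, and C2–C3, C3–C4 and the carbocycle form in one operation.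
3. 17 comes from angeloylation and C10-OH-directed reduction (sets C8) of the β-acyl α-methylene lactone 14.
4. 14 comes from a reagent-controlled boron syn-aldol/lactonisation of the "itaconyl" ketone 9 with (Z)-3-iodobut-2-enal 12 (sets C6 and C7).
5. 9 comes from catalytic asymmetric allylation of TMS-butynone (sets C10), ozonolysis, Zn allylation and oxidation. Ring order: lactone, then carbocycle, then furanone.

## Route

**Step 1**
Reactants: 1, 4-(trimethylsilyl)but-3-yn-2-one; 2, allylboronic acid pinacol ester
Product: 3, (R)-3-methyl-1-(trimethylsilyl)hex-5-en-1-yn-3-ol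
Conditions: valine-derived aminophenol catalyst (2.5 mol %, antipode chosen for Re-face delivery), NaOt-Bu (5 mol %), MeOH (2 equiv), toluene, 4→22 °C
Reagents that add atoms: allylB(pin), C=CCB1OC(C)(C)C(C)(C)O1
Why: Catalytic enantioselective allyl–B(pin) addition to a ketone, where the closed six-membered transition state distinguishes the linear alkynyl arm from methyl and sets C10 (R); residual enantiomer is removed as a diastereomer after step 9.

**Step 2**
Reactants: 3
Product: 4, (R)-triethyl{[3-methyl-1-(trimethylsilyl)hex-5-en-1-yn-3-yl]oxy}silane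
Conditions: TESOTf, 2,6-lutidine, CH2Cl2, 0 °C
Reagents that add atoms: triethylsilyl triflate, CC[Si](CC)(CC)OS(=O)(=O)C(F)(F)F
Why: Silyl triflate silylation of a hindered tertiary alcohol, which blocks retro-aldol and O-borylation later and does not touch C10.

**Step 3**
Reactants: 4
Product: 5, (R)-triethyl[(3-methylhex-5-en-1-yn-3-yl)oxy]silane
Conditions: K2CO3, MeOH, rt
Reagents that add atoms: none
Why: Methoxide protodesilylation cleaves only the alkynyl C–Si bond, and the tertiary TES ether survives.

**Step 4**
Reactants: 5
Product: 6, (R)-3-methyl-3-(triethylsilyloxy)pent-4-ynal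
Conditions: O3, CH2Cl2, −78 °C (Sudan III end-point); PPh3
Reagents that add atoms: ozone, [O-][O+]=O
Why: Ozonolysis, in which the terminal alkene reacts orders of magnitude faster than the alkyne, revealing the C8 aldehyde.

**Step 5**
Reactants: 6; 7, methyl 2-(bromomethyl)acrylate
Product: 8, methyl (6R)-4-hydroxy-6-methyl-2-methylidene-6-(triethylsilyloxy)oct-7-ynoate (C4/C8 epimers)
Conditions: Zn dust, THF/sat. aq NH4Cl, 0 °C; used crude
Reagents that add atoms: methyl 2-(bromomethyl)acrylate, C=C(CBr)C(=O)OC
Why: Zinc Barbier allylation forms C7–C8, and the new carbinol configuration does not matter because it is oxidised next; cold, neutral work-up avoids premature lactonisation.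

**Step 6**
Reactants: 8
Product: 9, methyl (R)-6-methyl-2-methylidene-4-oxo-6-(triethylsilyloxy)oct-7-ynoate
Conditions: Dess–Martin periodinane, NaHCO3, CH2Cl2, 0 °C
Reagents that add atoms: none
Why: Dess–Martin oxidation under near-neutral conditions gives the γ-keto-α-methylene ester without exo-to-endo alkene migration.

**Step 7**
Reactants: 10, but-2-yn-1-ol
Product: 11, (Z)-3-iodobut-2-en-1-ol
Conditions: Red-Al, THF, 0 °C→rt; then I2, −78 °C→rt
Reagents that add atoms: iodine, II
Why: Hydroxyl-directed trans-hydroalumination followed by iodinolysis with retention gives only the Z-iodide, which is the future 4Z geometry.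

**Step 8**
Reactants: 11
Product: 12, (Z)-3-iodobut-2-enal
Conditions: MnO2, CH2Cl2, rt, dark; used at once
Reagents that add atoms: none
Why: Neutral allylic oxidation with MnO2 preserves the Z-alkene.

**Step 9**
Reactants: 9; 12
Product: 13, methyl (3S,6R)-3-[(1S,2Z)-1-hydroxy-3-iodobut-2-en-1-yl]-6-methyl-2-methylidene-4-oxo-6-(triethylsilyloxy)oct-7-ynoate
Conditions: Ipc2BOTf (antipode chosen for Si-face attack on 12), i-Pr2NEt, CH2Cl2, −78 °C; add 12, −78→−20 °C; pH 7 buffer/MeOH/H2O2, 0 °C
Reagents that add atoms: aldehyde 12, C/C(I)=C/C=O
Why: Paterson boron aldol, in which enolisation at the more acidic, less hindered C7–H (C9 is neopentyl) gives the (Z)-enol borinate, the Zimmerman–Traxler chair gives the 6,7-syn adduct, and the Ipc ligands fix the absolute sense of C6/C7; using a γ-keto-α-methylene ester as donor is an untested substrate extension.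

**Step 10**
Reactants: 13
Product: 14, (4S,5S)-4-[(3R)-3-hydroxy-3-methylpent-4-ynoyl]-5-[(Z)-2-iodoprop-1-enyl]-3-methylidenedihydrofuran-2(3H)-one
Conditions: HF·pyridine, THF/pyridine, 0 °C→rt; then PPTS (cat.), PhH, 40 °C
Reagents that add atoms: none
Why: Acidic desilylation frees C10-OH and C6-OH lactonises onto the methyl ester, so the syn-aldol becomes the trans-6,7-lactone (also the thermodynamic C7 epimer), while the non-basic medium avoids retro-aldol and alkene migration.

**Step 11**
Reactants: 14
Product: 15, (4R,5S)-4-[(1S,3R)-1,3-dihydroxy-3-methylpent-4-yn-1-yl]-5-[(Z)-2-iodoprop-1-enyl]-3-methylidenedihydrofuran-2(3H)-one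
Conditions: Me4NBH(OAc)3, MeCN/AcOH 1:1, −30 °C
Reagents that add atoms: none
Why: Evans–Saksena hydroxyl-directed reduction, in which the C10-O-bound borohydride delivers hydride through a chair transition state with C7 and the C10 methyl equatorial and the slim ethynyl axial, giving 8S; lactone, acrylate, alkyne and vinyl iodide are inert.

**Step 12**
Reactants: 15; 16, angelic acid
Product: 17, (1S,3R)-3-hydroxy-1-{(2S,3R)-2-[(Z)-2-iodoprop-1-enyl]-4-methylidene-5-oxooxolan-3-yl}-3-methylpent-4-yn-1-yl (Z)-2-methylbut-2-enoate
Conditions: 16, 2,4,6-trichlorobenzoyl chloride, Et3N, toluene, rt; then 15, 75 °C (no DMAP)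
Reagents that add atoms: angelic acid, C/C=C(/C)C(=O)O
Why: Yamaguchi mixed-anhydride esterification without DMAP suppresses angelate-to-tiglate isomerisation, the tertiary propargylic OH is too hindered to react, and capping O8 also stops it trapping the acyl-Pd in step 13.

**Step 13 (key step)**
Reactants: 17; 18, carbon monoxide
Product: 19, (6R,7R,8S,10R)-8-angeloyloxy-10-hydroxy-3-oxogermacra-4Z,11(13)-dien-1-yn-6,12-olide (ten-membered enynone, trans-lactone)
Conditions: PdCl2(PPh3)2 (10 mol %), CuI (5 mol %), Et3N, CO (1 atm), THF, 25–40 °C, syringe-pump addition of 17 (final ≤1 mM)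
Reagents that add atoms: carbon monoxide, [C-]#[O+]
Why: Proposed new method: intramolecular carbonylative Sonogashira macrocyclisation, in which Pd(0) inserts into the (Z)-C4–I bond with retention, CO insertion gives the C3 acyl-Pd, and the tethered copper acetylide (C2) captures it and reductively eliminates to the ynone; the non-carbonylative closure would need a far more strained nine-membered enyne, the trans-lactone, Z-alkene and gem-disubstituted C10 pre-fold the chain, dilution suppresses dimers, and the closest known chemistry is intermolecular carbonylative Sonogashira coupling of vinyl/aryl iodides with tertiary propargylic alcohols, carbonylative Stille macrocyclisation, and ten-membered enyne closures; no stereocentre is touched.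

**Step 14**
Reactants: 19
Product: 20, lychnopholide
Conditions: (p-CF3C6H4)3PAuCl/AgOTf (5 mol %), wet toluene, rt
Reagents that add atoms: none (water is catalytic: added at C1, expelled from C3)
Why: Gold(I)-catalysed conversion of a γ-hydroxy-ynone to a 3(2H)-furanone, where water adds at C1 to give the 1,3-diketone, C10-OH closes on C3 and dehydration forms C2=C3, helped by release of cycloalkyne strain; the C10–O bond is never broken, so configuration is retained.

## Compound list
1 | 4-(trimethylsilyl)but-3-yn-2-one | CC(=O)C#C[Si](C)(C)C | starting material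
2 | allylboronic acid pinacol ester | C=CCB1OC(C)(C)C(C)(C)O1 | starting material
3 | (R)-3-methyl-1-(trimethylsilyl)hex-5-en-1-yn-3-ol | C=CC[C@@](C)(O)C#C[Si](C)(C)C | intermediate
4 | TES ether of 3 | C=CC[C@@](C)(O[Si](CC)(CC)CC)C#C[Si](C)(C)C | intermediate
5 | (R)-triethyl[(3-methylhex-5-en-1-yn-3-yl)oxy]silane | C=CC[C@@](C)(O[Si](CC)(CC)CC)C#C | intermediate
6 | (R)-3-methyl-3-(triethylsilyloxy)pent-4-ynal | O=CC[C@@](C)(O[Si](CC)(CC)CC)C#C | intermediate
7 | methyl 2-(bromomethyl)acrylate | C=C(CBr)C(=O)OC | starting material
8 | homoallylic alcohol (C8 epimers) | C=C(CC(O)C[C@@](C)(O[Si](CC)(CC)CC)C#C)C(=O)OC | intermediate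
9 | γ-keto-α-methylene ester | C=C(CC(=O)C[C@@](C)(O[Si](CC)(CC)CC)C#C)C(=O)OC | intermediate
10 | but-2-yn-1-ol | CC#CCO | starting material
11 | (Z)-3-iodobut-2-en-1-ol | C/C(I)=C/CO | intermediate
12 | (Z)-3-iodobut-2-enal | C/C(I)=C/C=O | intermediate
13 | syn-aldol adduct | C=C(C(=O)OC)[C@@H]([C@H](O)/C=C(/C)I)C(=O)C[C@@](C)(O[Si](CC)(CC)CC)C#C | intermediate
14 | β-acyl α-methylene trans-lactone | C=C1C(=O)O[C@H](/C=C(/C)I)[C@H]1C(=O)C[C@@](C)(O)C#C | intermediate
15 | 8S,10R diol lactone | C=C1C(=O)O[C@H](/C=C(/C)I)[C@H]1[C@@H](O)C[C@@](C)(O)C#C | intermediate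
16 | angelic acid | C/C=C(/C)C(=O)O | starting material
17 | seco-precursor (vinyl iodide / alkynol angelate) | C=C1C(=O)O[C@H](/C=C(/C)I)[C@H]1[C@@H](OC(=O)/C(C)=C\C)C[C@@](C)(O)C#C | intermediate
18 | carbon monoxide | [C-]#[O+] | starting material
19 | macrocyclic γ-hydroxy-ynone | C=C1C(=O)O[C@@H]2/C=C(/C)C(=O)C#C[C@](C)(O)C[C@H](OC(=O)/C(C)=C\C)[C@@H]12 | intermediate
20 | lychnopholide | C=C1C(=O)O[C@@H]2/C=C(/C)C3=CC(=O)[C@@](C)(C[C@H](OC(=O)/C(C)=C\C)[C@@H]12)O3 | target

## Summary
Total steps: 14.
Longest linear sequence: 12 (steps 1–6 and 9–14, from compound 1).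

Steps most likely to fail:
1. **Step 13, carbonylative macrocyclisation.** Risks are oligomers, acyl-Pd insertion into the α-methylene lactone, and Pd(0) ionisation of the allylic lactone C6–O bond.
   Fallback: reverse the ring order. Make the 5-alkenyl-3(2H)-furanone first by the precedented intermolecular Pd/CO coupling of the alkynol with a protected (Z)-3-iodobutenol. Then close the ten-membered ring at C6–C7 by intramolecular Zn/Cr-mediated 2-(alkoxycarbonyl)allylation of the C6 enal.
2. **Step 9, boron aldol of the itaconyl ketone.** Risks are γ-attack, isomerisation to the conjugated enedione, and modest facial control.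
   Fallback: abandon the enolate. Elaborate aldehyde 6 into a geometrically defined 3-substituted 2-(methoxycarbonyl)allylboronate that already carries the C8 carbinol. A stereospecific allylboration/lactonisation of 12 then sets C6 and C7.
3. **Step 11, directed reduction at C8.** Risks are slow boron exchange at the tertiary carbinol and only a small methyl/ethynyl bias.
   Fallback: accept or deliberately make the 8-epimer (for example by chelation-controlled reduction). Then install the angelate with inversion by Mitsunobu esterification with angelic acid, replacing step 12.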